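**Conventions.** Oxolane atoms are O1 and C2–C5 (C2 is the lactone carbonyl carbon in every lactone intermediate). Dihydrobenzofuran atoms carry primes (O1′, C2′, C3′, C3a′, C4′–C7′, C7a′), and ring A is its benzo ring. ArP = 4-(benzyloxy)phenyl and ArR = 3,5-bis(benzyloxy)phenyl. Compound numbers are those of the steps below.

## Analysis of the target

The target 41 (C42H34O10) is a 2,3,4,5-tetraaryl oxolane whose C3 aryl group is ring A of a trans-2,3-diaryl-2,3-dihydrobenzofuran. It carries eight free phenols: three 4-hydroxyphenyl groups (on C2, C5, C2′), two 3,5-dihydroxyphenyl groups (on C4, C3′) and the resorcinol-derived ring A. There are six stereocentres. C2 (S), C3 (S), C4 (R) and C5 (S) sit on the oxolane, with the aryl groups of C2, C3 and C4 on one face and that of C5 on the other (2,3-cis, 3,4-cis, 4,5-trans). C2′ (R) and C3′ (R) are trans on the dihydrobenzofuran, and ring A holds the two sets apart, so neither can simply be relayed to the other. Every oxygen-bearing benzylic carbon (C2, C5, C2′) has a para-oxygenated aryl group and ionises easily under acid, which drifts the rings towards trans arrangements. The contiguous cis triad C2–C3–C4 is therefore contra-thermodynamic and must be made late and kinetically, and the phenols are best masked as benzyl ethers removable under neutral hydrogenolysis. The difficulty lies in this crowded triad and in ring A, a 1,2,3,5-tetrasubstituted benzene with two vicinal carbon substituents beside an oxygen. That pattern is the handle of the plan: C4′ (bonded to C3) and C3a′ (bonded to C3′) are adjacent and C7a′ next to C3a′ bears oxygen, which is what a 3-alkoxyaryne leaves when it inserts into the bond between the α-carbon and the ketone of a β-keto ester. Ring A is therefore delivered as aryne 23 and welded between lactone 22, which already holds C4 and C5, and the aroyl group that becomes C3′.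

## Retrosynthetic reasoning

**41 ⇒ 40.** The eight O–benzyl bonds are cut last. Hydrogenolysis is neutral, so none of the acid-labile benzylic C–O bonds of the two oxygen rings is put at risk, and one protecting group serves from the first step to the last.

**40 ⇒ 39 ⇒ 36 + 38.** The C2–H bond and the C2–aryl bond are cut, which makes C2 the carbonyl carbon of lactone 36. The order of the forward events matters: the aryl group (as the weakly basic aryl-cerium reagent 38, made from bromide 11) enters first and hydride second, so that the small nucleophile attacks the oxocarbenium ion anti to the C3 aryl group and leaves the 2,3-cis relation. The reverse order would give trans.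

**36 ⇒ 34.** Only the C3–H bond is changed. C3 is α to the lactone carbonyl, so it is the one stereocentre that can be erased (enolate 35) and rewritten by kinetic protonation. This allows ring A to be attached earlier without any stereocontrol at C3.

**34 ⇒ 27 + 31.** The bonds C3′–C2′ and C2′–O1′ are cut as a [4+1] annulation between ortho-quinone methide 32 (from sulfone 27) and the ylide 33 of chiral sulfonium salt 31. Sulfone 27 goes back through benzhydrol 26 and phenol 25 to ketone 24: the ketone carbon is C3′ at the right oxidation level, and the benzyloxy group ortho to it is O1′, which can be unmasked selectively because it chelates with that ketone. The ketone must be consumed before any aryl-metal reagent meets the lactone, which fixes this ring closure before the oxolane endgame. Salt 31 comes from sulfide 29 (one step from 28) and alcohol 30.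

**24 ⇒ 22 + 7 (key disconnection).** The bonds C3–C4′ and C3a′–C3′ are cut together. Forward, aryne 23, released from silyl triflate 7, inserts into the C3–acyl bond of β-keto lactone 22. Cutting here removes the need for any regioselective substitution on a ring that would otherwise compete with two other resorcinol rings, and it brings in ring A, C3′ and the C3′ aryl group in one operation.

**22 ⇒ 19 + 20.** The C3–acyl bond is a crossed Claisen condensation between the enolate of trans lactone 19 and the non-enolisable ester 20.

**19 ⇒ 17 ⇒ 16 ⇒ 13 + 14.** The lactone is opened to hydroxy ester 17, whose two stereocentres come from racemic keto ester 16 by a reduction run under dynamic kinetic resolution. The stereocentre of 16 is α to a ketone and benzylic, so it is deliberately labile. C4 is fixed in the reduction, and C5 is then set thermodynamically by equilibration of the lactone. Keto ester 16 is the alkylation product of deoxybenzoin 13 with 14. Ketone 13 comes from Weinreb amide 10 and bromide 11, and 10 from acid 8 through ester 9.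

**7 ⇒ 4 ⇒ 3 ⇒ 2 ⇒ 1.** The silyl triflate is made from bromophenol 3 by the silyl ether 4, and 3 from phloroglucinol 1 through dibenzyl ether 2. The oxygen that ends up flanking silicon is the one that directs the aryne regiochemistry and later becomes O1′.

## Alternatives that were turned down

**Alternative 1: ylide annulation of an enone through a donor–acceptor cyclopropane.**
- Disconnection: C4–C5 and C5–O1, taken at the 4,5-dihydrofuran level, so that dihydrofuran A1 comes from α-aryl enone A2 and a benzylic sulfonium ylide such as 33a.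
- Forward key step: the ylide carbon would add to the β-carbon of A2 and close cyclopropane A3. A Lewis acid would reopen A3 at its aryl-bearing donor carbon and the enolate oxygen would recapture the benzylic cation, giving the 4,5-trans ring of A1 in one flask. Saturation of C2=C3 would complete the oxolane.
- In favour: it is the most convergent assembly of the oxolane, two bonds and the ring in one operation. It needs no lactone, no organocerium step and no separate correction of C3, and a syn addition to C2=C3 would set C2 and C3 cis to each other by mechanism. On step economy in the oxolane part it is stronger than the chosen route.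
- Against, for this target: the β-carbon of A2 is flanked by an α-aryl group that is itself ortho-substituted and twisted, so conjugate addition is slow and carbonyl attack (epoxide formation) competes. C4 is created in that addition with no nearby stereocentre, so its absolute configuration rests entirely on the chiral sulfide. The final reduction of A1 meets a tetrasubstituted enol ether whose two faces each carry one aryl group (C4 up, C5 down), so the facial outcome that fixes both C2 and C3 is hard to predict. A2 also presupposes a finished ring A, so the vicinal substitution problem is only moved.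
- Comparison: the chosen route is longer in the oxolane part but builds ring A in the same step that attaches it. C4 comes from a catalyst-controlled reduction, C5 from thermodynamics, and C3 and C2 are then set one at a time, each next to a single identified controlling group.

**Alternative 2: ortho-quinone methide [4+1] as the last ring closure.**
- Disconnection: C3′–C2′ and C2′–O1′, cut on a finished oxolane.
- Forward key step: a carbonate base would unmask the ortho-quinone methide from phenol sulfone A5. The ylide 33, whose handedness is selected for 2′R,3′R, would add to the methide carbon and the phenoxide would displace the sulfide to give A4, which is the same compound as 40.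
- In favour: the annulation would end directly in the fully protected target. No enolisable lactone would be exposed to the basic ylide conditions, and C3 could no longer epimerise. This is a real advantage over the chosen route, where the annulation precedes the C3 correction and that correction must then be done on a very hindered enolate.
- Against, for this target: the C3′ carbon would have to travel through aryl-metal addition and Lewis-acidic silane reduction as a ketone (which competes with the lactone for the aryl nucleophile) or as a benzhydrol (which ionises under the Lewis acid), so masking steps are needed. The methide carbon would sit next to a fully substituted oxolane rather than a flat lactone, which makes ylide approach harder and the substrate's facial bias unknowable. It also leaves open how ring A is made.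
- Comparison: the chosen route uses the same annulation but earlier, straight after the ketone has been produced by the aryne insertion, with no masking and with a less crowded neighbour. The price is the late C3 protonation.

**Alternative 3: carbene-catalysed homoenolate annulation to a cis lactone.**
- Disconnection: C2–C3 and O1–C5, with the lactone carbonyl at C5 instead of C2.
- Forward key step: a chiral triazolium-derived carbene would turn enal A7 into a homoenolate whose β-carbon adds to aldehyde A8. The resulting alkoxide would be acylated by the acyl azolium to close the 2,3-cis lactone A6.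
- In favour: a catalytic asymmetric C–C bond formation would set the 2,3-cis relation in the ring-forming step, the very relation the chosen route has to obtain from an oxocarbenium reduction. On that point it is stronger, and it is convergent.
- Against, for this target: A7 is an α,β-diaryl enal, and α-branching retards formation and β-reactivity of the homoenolate, while aromatic aldehydes such as A8 invite benzoin-type side reactions. The chiral dihydrobenzofuran already present in A7 makes the catalyst work against or with a remote bias. C4 would form as its more stable epimer and need the same kind of kinetic protonation as C3 in the chosen route. The last aryl group at C5 would have to enter trans to the C4 aryl group, which hydride reduction of an aryl lactol cannot give. A Friedel–Crafts-type C-arylation of an oxocarbenium ion would be required, exposing the acid-labile all-cis array to a Lewis acid. Ring A is again presupposed.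
- Comparison: the chosen route has no step that sets 2,3-cis catalytically, but its lactone carbonyl sits at C2, where hydride-after-aryl gives the required relation, and it solves the ring A substitution pattern that this alternative takes for granted.

Key step: step 12

**Assumption:** the ylide from one enantiomer of the limonene-derived sulfide is taken to favour the (2′R,3′R) ring in step 18, by analogy with its face selectivity towards aldehydes; that enantiomer is chosen by a model annulation, the sulfide being made in the same way from either hand of limonene.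

## Route

Step 1
Reactants: 1 phloroglucinol
Product: 2 3,5-bis(benzyloxy)phenol
Conditions: BnBr (2.0 equiv), K2CO3, DMF, 0 °C to rt; chromatography
Reagents that add atoms: benzyl bromide, BrCc1ccccc1
Why: Williamson etherification of two of three equivalent hydroxyls, controlled only by stoichiometry; the mono- and tribenzyl ethers are removed by chromatography, which is acceptable for the first step from a cheap material.

Step 2
Reactants: 2 3,5-bis(benzyloxy)phenol
Product: 3 2-bromo-3,5-bis(benzyloxy)phenol
Conditions: N-bromosuccinimide (1.0 equiv), CH2Cl2, −78 to −40 °C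
Reagents that add atoms: N-bromosuccinimide, O=C1CCC(=O)N1Br
Why: Electrophilic aromatic bromination; in a non-polar solvent at low temperature the free hydroxyl should steer bromine to its own ortho position rather than to the carbon flanked by two benzyloxy groups, and one equivalent avoids dibromination.

Step 3
Reactants: 3 2-bromo-3,5-bis(benzyloxy)phenol
Product: 4 [2-bromo-3,5-bis(benzyloxy)phenoxy]trimethylsilane
Conditions: (Me3Si)2NH, THF, 70 °C; evaporation
Reagents that add atoms: hexamethyldisilazane, C[Si](C)(C)N[Si](C)(C)C
Why: O-silylation of the phenol with a silazane forms only ammonia as by-product, so the silyl ether can be used after evaporation.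

Step 4
Reactants: 4 [2-bromo-3,5-bis(benzyloxy)phenoxy]trimethylsilane
Product: 7 3,5-bis(benzyloxy)-2-(trimethylsilyl)phenyl trifluoromethanesulfonate, via aryllithium 5 (not isolated), via lithium silylphenoxide 6 (not isolated)
Conditions: n-BuLi, THF, −100 to −78 °C; then Tf2O, −78 °C
Reagents that add atoms: trifluoromethanesulfonic anhydride, O=S(=O)(OS(=O)(=O)C(F)(F)F)C(F)(F)F
Why: Bromine–lithium exchange is far faster than benzylic lithiation at this temperature; aryllithium 5 undergoes 1,3 oxygen-to-carbon silyl migration (retro-Brook rearrangement) to phenoxide 6, which is triflated, the standard route to ortho-silylaryl triflates.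

Step 5
Reactants: 8 3,5-dihydroxyphenylacetic acid
Product: 9 benzyl [3,5-bis(benzyloxy)phenyl]acetate
Conditions: BnBr (3.3 equiv), K2CO3, DMF, 50 °C
Reagents that add atoms: benzyl bromide, BrCc1ccccc1
Why: Exhaustive O-benzylation (two Williamson etherifications and carboxylate alkylation) protects both phenols and activates the acid as an ester in one operation.

Step 6
Reactants: 9 benzyl [3,5-bis(benzyloxy)phenyl]acetate
Product: 10 2-[3,5-bis(benzyloxy)phenyl]-N-methoxy-N-methylacetamide
Conditions: MeNH(OMe)·HCl, i-PrMgCl, THF, −20 °C; dilute HCl work-up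
Reagents that add atoms: N,O-dimethylhydroxylamine hydrochloride, CNOC.Cl
Why: Direct aminolysis of the ester by the chloromagnesium amide generated in the flask (Weinreb amide formation); the low temperature keeps enolisation of the arylacetate from interfering.

Step 7
Reactants: 10 2-[3,5-bis(benzyloxy)phenyl]-N-methoxy-N-methylacetamide; 11 1-(benzyloxy)-4-bromobenzene
Product: 13 1-[4-(benzyloxy)phenyl]-2-[3,5-bis(benzyloxy)phenyl]ethan-1-one, via arylmagnesium bromide 12 (not isolated)
Conditions: 11, Mg, THF, 40 °C; then 10, THF, 0 °C; dilute HCl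
Reagents that add atoms: none
Why: Weinreb ketone synthesis; the chelated tetrahedral adduct survives until work-up, so the Grignard reagent adds once only and the deoxybenzoin is released on acidification.

Step 8
Reactants: 13 1-[4-(benzyloxy)phenyl]-2-[3,5-bis(benzyloxy)phenyl]ethan-1-one; 14 ethyl bromoacetate
Product: 16 ethyl 4-ArP-3-ArR-4-oxobutanoate (racemic), via lithium enolate 15 (not isolated)
Conditions: LiN(SiMe3)2 (1.05 equiv), THF, −78 °C; then 14, −78 to 0 °C
Reagents that add atoms: none
Why: Enolate alkylation; the methylene between the carbonyl and the aryl ring is deprotonated cleanly and the enolate reacts with a reactive primary bromide by SN2, with one equivalent of base limiting dialkylation; the new stereocentre is racemic and intentionally labile.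

Step 9
Reactants: 16 ethyl 4-ArP-3-ArR-4-oxobutanoate (racemic)
Product: 17 ethyl (3R,4R)-4-ArP-3-ArR-4-hydroxybutanoate
Conditions: RuCl[(R,R)-TsDPEN](p-cymene) (1 mol %), HCO2H/Et3N (1:2), DMF, 40 °C
Reagents that add atoms: none
Why: Noyori–Ikariya transfer hydrogenation under dynamic kinetic resolution: the α-centre (benzylic and α to the ketone) racemises through the enol in the amine-rich medium, the (R,R) catalyst delivers hydride to give the (R)-carbinol as it does for aryl alkyl ketones, and the ketone enantiomer whose α-aryl group lies anti to the incoming hydride (Felkin–Anh) reacts faster, giving the syn (3R,4R) product. This step fixes C4 of the target.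

Step 10
Reactants: 17 ethyl (3R,4R)-4-ArP-3-ArR-4-hydroxybutanoate
Product: 19 (4R,5S)-5-ArP-4-ArR-oxolan-2-one, via cis lactone 18 (not isolated)
Conditions: CF3CO2H (10 vol %), CH2Cl2, 0 °C to rt
Reagents that add atoms: none
Why: Acid-catalysed lactonisation with retention gives cis lactone 18; reversible SN1 ionisation of its C5–O bond (para-benzyloxybenzyl cation, internal return of the carboxyl group) then epimerises C5 to the more stable 4,5-trans lactone. C5 is thus set under thermodynamic control while C4 is not touched.

Step 11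
Reactants: 19 (4R,5S)-5-ArP-4-ArR-oxolan-2-one; 20 methyl 3,5-bis(benzyloxy)benzoate
Product: 22 (3R,4R,5S)-3-[3,5-bis(benzyloxy)benzoyl]-5-ArP-4-ArR-oxolan-2-one, via lithium enolate 21 (not isolated)
Conditions: LiN(SiMe3)2 (2.2 equiv), THF, −78 °C; then 20, −78 to 0 °C; dilute HCl
Reagents that add atoms: none
Why: Crossed Claisen condensation of a lactone enolate with a non-enolisable ester; the second equivalent of base deprotonates the β-keto lactone and drives the equilibrium, and C3 settles trans to the C4 aryl group (it remains epimerisable).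

Step 12
Reactants: 22 (3R,4R,5S)-3-[3,5-bis(benzyloxy)benzoyl]-5-ArP-4-ArR-oxolan-2-one; 7 3,5-bis(benzyloxy)-2-(trimethylsilyl)phenyl trifluoromethanesulfonate
Product: 24 (3R,4R,5S)-3-{3,5-bis(benzyloxy)-2-[3,5-bis(benzyloxy)benzoyl]phenyl}-5-ArP-4-ArR-oxolan-2-one, via aryne 23 (not isolated)
Conditions: CsF (3 equiv), 7 (1.3 equiv), MeCN, 80 °C
Reagents that add atoms: none
Why: Fluoride attacks silicon of 7 and expels triflate to release aryne 23, and the same base deprotonates 22 at C3, its most acidic position. The enolate carbon adds to the aryne carbon remote from the flanking benzyloxy group (C3–C4′), the aryl anion formed beside that oxygen attacks the neighbouring ketone carbonyl in a 4-exo-trig closure, and the strained four-membered alkoxide opens by retro-aldol cleavage of the old C3–acyl bond (net formation of C3a′–C3′), leaving the lactone enolate, which is protonated. The closest known reaction is the aryne acyl-alkylation of β-keto esters, α-substituted and lactone examples included, with ortho-silylaryl triflates and CsF in hot acetonitrile. No ring of the product is closed; the only ring formed is the transient four-membered alkoxide. No stereocentre is set under control: C4 and C5 are spectators and C3 is re-formed by protonation of the enolate as the more stable 3,4-trans epimer, to be corrected in step 19. The step needs regioselectivity, secured by the benzyloxy group next to the aryne, which polarises the triple bond so that the nucleophile attacks the far carbon and the negative charge develops beside oxygen; this places the ketone next to the future O1′. It also needs C- over O-arylation and attack of the aryl anion on the ketone and not the lactone carbonyl; the softer carbon terminus of the stabilised enolate, the greater electrophilicity of the ketone and the slow release of the aryne from sparingly soluble CsF favour both.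

Step 13
Reactants: 24 aroyl-aryl lactone from step 12
Product: 25 (3R,4R,5S)-3-{5-(benzyloxy)-2-[3,5-bis(benzyloxy)benzoyl]-3-hydroxyphenyl}-5-ArP-4-ArR-oxolan-2-one
Conditions: BCl3 (1.1 equiv), CH2Cl2, −78 °C; aqueous work-up
Reagents that add atoms: none
Why: Chelation-directed ether cleavage: boron binds the ketone oxygen and the ortho ether oxygen in a six-membered chelate and only that benzyl group is lost; the six other benzyl ethers have no chelating neighbour and survive one equivalent at low temperature.

Step 14
Reactants: 25 ortho-hydroxy ketone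
Product: 26 (3R,4R,5S)-3-{5-(benzyloxy)-2-[ArR(hydroxy)methyl]-3-hydroxyphenyl}-5-ArP-4-ArR-oxolan-2-one (both carbinol epimers)
Conditions: NaBH4, CeCl3·7H2O, MeOH/THF, −20 to 0 °C
Reagents that add atoms: none
Why: Luche reduction of the diaryl ketone; the lactone is inert to borohydride at this temperature and the weakly acidic medium keeps the new alkoxide from opening it. The carbinol configuration is irrelevant because this carbon is flattened in step 18.

Step 15
Reactants: 26 ortho-hydroxy benzhydrol
Product: 27 (3R,4R,5S)-3-{5-(benzyloxy)-2-[ArR(4-methylbenzenesulfonyl)methyl]-3-hydroxyphenyl}-5-ArP-4-ArR-oxolan-2-one (both epimers)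
Conditions: 4-MeC6H4SO2H (1.5 equiv), CH2Cl2, rt
Reagents that add atoms: p-toluenesulfinic acid, Cc1ccc(cc1)S(=O)O
Why: SN1 substitution: the benzhydrol, activated by the ortho hydroxyl and the para benzyloxy group, ionises under the acidity of the reagent and the cation is captured at sulfur, giving a storable sulfone precursor of the quinone methide.

Step 16
Reactants: 28 limonene
Product: 29 isothiocineole
Conditions: S8, γ-terpinene, 125 °C, neat; distillation
Reagents that add atoms: sulfur, S1SSSSSSS1
Why: Known one-step radical sulfur transfer across both alkenes of limonene with γ-terpinene as hydrogen donor; the stereocentre of limonene is kept and fixes the bicyclic framework.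

Step 17
Reactants: 29 isothiocineole; 30 [4-(benzyloxy)phenyl]methanol
Product: 31 6-[4-(benzyloxy)benzyl]isothiocineolium tetrafluoroborate
Conditions: HBF4·OEt2, CH2Cl2, 0 °C to rt; precipitation with Et2O
Reagents that add atoms: tetrafluoroboric acid, [H+].F[B-](F)(F)F
Why: S-alkylation of the sulfide by the para-benzyloxybenzyl cation generated from the alcohol with a non-nucleophilic acid (SN1); alkylation should occur on the less hindered lone pair to give one sulfonium diastereomer.

Step 18
Reactants: 27 phenol sulfone; 31 6-[4-(benzyloxy)benzyl]isothiocineolium tetrafluoroborate, of the enantiomeric series that gives the (2′R,3′R) ring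
Product: 34 (3R,4R,5S)-5-ArP-4-ArR-3-[(2R,3R)-6-(benzyloxy)-2-ArP-3-ArR-2,3-dihydro-1-benzofuran-4-yl]oxolan-2-one, via ortho-quinone methide 32 (not isolated), via sulfonium ylide 33 (not isolated)
Conditions: Cs2CO3 (3 equiv), MeCN/CH2Cl2, −20 °C to rt
Reagents that add atoms: none
Why: Proposed new method: carbonate converts 27 into ortho-quinone methide 32 (loss of sulfinate from the phenoxide) and 31 into ylide 33; the ylide carbon adds to the methide carbon (C3′–C2′), which re-aromatises ring A, and the phenoxide displaces the sulfide by 5-exo-tet SN2 (C2′–O1′), the anti mode of addition leading to the trans ring; the chiral sulfide fixes the conformation and exposed face of the ylide and hence C2′, and C3′ follows from the trans preference; the closest known reactions are the [4+1] annulation of sulfonium ylides with ortho-quinone methides generated from 2-(tosylmethyl)phenols under carbonate base and the isothiocineole-mediated asymmetric epoxidation with benzylic sulfonium ylides, while reagent-controlled induction by such a ylide on a quinone methide has not been shown.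

Step 19
Reactants: 34 dihydrobenzofuranyl lactone (3,4-trans)
Product: 36 (3S,4R,5S)-5-ArP-4-ArR-3-[(2R,3R)-6-(benzyloxy)-2-ArP-3-ArR-2,3-dihydro-1-benzofuran-4-yl]oxolan-2-one, via lithium enolate 35 (not isolated)
Conditions: LiN(i-Pr)2, THF, −78 °C; 2,6-di-tert-butyl-4-methylphenol, −78 °C; AcOH quench
Reagents that add atoms: none
Why: Kinetic diastereoselective protonation: deprotonation erases C3 in planar enolate 35, and the hindered phenol should deliver the proton to the face anti to the C4 aryl group, which places ring A cis to that group (the less stable epimer); the cold acetic acid quench prevents re-equilibration.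

Step 20
Reactants: 36 3,4-cis lactone; 11 1-(benzyloxy)-4-bromobenzene
Product: 39 (3S,4R,5S)-2,5-di-ArP-4-ArR-3-[(2R,3R)-6-(benzyloxy)-2-ArP-3-ArR-2,3-dihydro-1-benzofuran-4-yl]oxolan-2-ol (both anomers), via aryllithium 37 (not isolated), via arylcerium dichloride 38 (not isolated)
Conditions: 11, n-BuLi, THF, −78 °C; CeCl3, −78 °C; then 36, −78 °C; AcOH then pH 7 buffer; used crude
Reagents that add atoms: none
Why: Organocerium addition to the lactone carbonyl; the reagent is nucleophilic but barely basic, so the acidic C3–H is not removed, and the tetrahedral alkoxide persists at −78 °C so that only one aryl group adds. The anomeric configuration is irrelevant.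

Step 21
Reactants: 39 lactol
Product: 40 octa-O-benzyl ether of the target, (2S,3S,4R,5S)-2,5-di-ArP-4-ArR-3-[(2R,3R)-6-(benzyloxy)-2-ArP-3-ArR-2,3-dihydro-1-benzofuran-4-yl]oxolane
Conditions: Et3SiH, BF3·OEt2, CH2Cl2, −78 °C
Reagents that add atoms: none
Why: Ionic hydrogenation of the lactol: the Lewis acid ionises it to a 2-aryl oxocarbenium ion and the silane delivers hydride to the face opposite the C3 and C4 aryl groups, which leaves the C2 aryl group cis to ring A; the low temperature suppresses proton loss to the enol ether and acid epimerisation of C2.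

Step 22
Reactants: 40 octa-O-benzyl ether
Product: 41 target, (2S,3S,4R,5S)-2,5-bis(4-hydroxyphenyl)-4-(3,5-dihydroxyphenyl)-3-[(2R,3R)-3-(3,5-dihydroxyphenyl)-6-hydroxy-2-(4-hydroxyphenyl)-2,3-dihydro-1-benzofuran-4-yl]oxolane
Conditions: H2 (1 atm), 10% Pd/C, EtOAc/MeOH, rt; stopped at the calculated uptake
Reagents that add atoms: none
Why: Catalytic hydrogenolysis of eight primary aryl benzyl ethers under neutral conditions; the secondary, hindered, cyclic benzylic C–O bonds of the two oxygen rings are cleaved much more slowly, and no acid is present to epimerise C2, C5 or C2′.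

## Compound list

1 | phloroglucinol | Oc1cc(O)cc(O)c1 | starting material
2 | 3,5-bis(benzyloxy)phenol | Oc1cc(OCc9ccccc9)cc(OCc9ccccc9)c1 | intermediate
3 | 2-bromo-3,5-bis(benzyloxy)phenol | Oc1cc(OCc9ccccc9)cc(OCc9ccccc9)c1Br | intermediate
4 | [2-bromo-3,5-bis(benzyloxy)phenoxy]trimethylsilane | C[Si](C)(C)Oc1cc(OCc9ccccc9)cc(OCc9ccccc9)c1Br | intermediate
5 | [2,4-bis(benzyloxy)-6-(trimethylsilyloxy)phenyl]lithium (formed in the flask) | [Li]c1c(O[Si](C)(C)C)cc(OCc9ccccc9)cc1OCc9ccccc9 | intermediate
6 | lithium 3,5-bis(benzyloxy)-2-(trimethylsilyl)phenoxide (formed in the flask) | [Li+].[O-]c1cc(OCc9ccccc9)cc(OCc9ccccc9)c1[Si](C)(C)C | intermediate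
7 | 3,5-bis(benzyloxy)-2-(trimethylsilyl)phenyl trifluoromethanesulfonate | C[Si](C)(C)c1c(OS(=O)(=O)C(F)(F)F)cc(OCc9ccccc9)cc1OCc9ccccc9 | intermediate
8 | 3,5-dihydroxyphenylacetic acid | OC(=O)Cc1cc(O)cc(O)c1 | starting material
9 | benzyl [3,5-bis(benzyloxy)phenyl]acetate | O=C(Cc1cc(OCc9ccccc9)cc(OCc9ccccc9)c1)OCc9ccccc9 | intermediate
10 | 2-[3,5-bis(benzyloxy)phenyl]-N-methoxy-N-methylacetamide | CON(C)C(=O)Cc1cc(OCc9ccccc9)cc(OCc9ccccc9)c1 | intermediate
11 | 1-(benzyloxy)-4-bromobenzene | Brc1ccc(OCc9ccccc9)cc1 | starting material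
12 | [4-(benzyloxy)phenyl]magnesium bromide (formed in the flask) | Br[Mg]c1ccc(OCc9ccccc9)cc1 | intermediate
13 | 1-[4-(benzyloxy)phenyl]-2-[3,5-bis(benzyloxy)phenyl]ethan-1-one | O=C(Cc1cc(OCc9ccccc9)cc(OCc9ccccc9)c1)c1ccc(OCc9ccccc9)cc1 | intermediate
14 | ethyl bromoacetate | CCOC(=O)CBr | starting material
15 | lithium (Z)-enolate of 13 (formed in the flask) | [Li+].[O-]/C(=C\c1cc(OCc9ccccc9)cc(OCc9ccccc9)c1)c1ccc(OCc9ccccc9)cc1 | intermediate
16 | ethyl 4-[4-(benzyloxy)phenyl]-3-[3,5-bis(benzyloxy)phenyl]-4-oxobutanoate (racemic) | CCOC(=O)CC(c1cc(OCc9ccccc9)cc(OCc9ccccc9)c1)C(=O)c1ccc(OCc9ccccc9)cc1 | intermediate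
17 | ethyl (3R,4R)-4-[4-(benzyloxy)phenyl]-3-[3,5-bis(benzyloxy)phenyl]-4-hydroxybutanoate | CCOC(=O)C[C@H](c1cc(OCc9ccccc9)cc(OCc9ccccc9)c1)[C@@H](O)c1ccc(OCc9ccccc9)cc1 | intermediate
18 | (4R,5R)-5-[4-(benzyloxy)phenyl]-4-[3,5-bis(benzyloxy)phenyl]oxolan-2-one, cis lactone (formed in the flask) | O=C1O[C@@H](c2ccc(OCc9ccccc9)cc2)[C@@H](c2cc(OCc9ccccc9)cc(OCc9ccccc9)c2)C1 | intermediate
19 | (4R,5S)-5-[4-(benzyloxy)phenyl]-4-[3,5-bis(benzyloxy)phenyl]oxolan-2-one, trans lactone | O=C1O[C@H](c2ccc(OCc9ccccc9)cc2)[C@@H](c2cc(OCc9ccccc9)cc(OCc9ccccc9)c2)C1 | intermediate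
20 | methyl 3,5-bis(benzyloxy)benzoate | COC(=O)c1cc(OCc9ccccc9)cc(OCc9ccccc9)c1 | starting material
21 | lithium enolate of 19 (formed in the flask) | [Li+].[O-]C1O[C@H](c2ccc(OCc9ccccc9)cc2)[C@@H](c2cc(OCc9ccccc9)cc(OCc9ccccc9)c2)C=1 | intermediate
22 | (3R,4R,5S)-3-[3,5-bis(benzyloxy)benzoyl]-5-[4-(benzyloxy)phenyl]-4-[3,5-bis(benzyloxy)phenyl]oxolan-2-one | O=C1O[C@H](c2ccc(OCc9ccccc9)cc2)[C@@H](c2cc(OCc9ccccc9)cc(OCc9ccccc9)c2)[C@@H]1C(=O)c1cc(OCc9ccccc9)cc(OCc9ccccc9)c1 | intermediate
23 | 3,5-bis(benzyloxy)benzyne (formed in the flask) | C1#CC(OCc9ccccc9)=CC(OCc9ccccc9)=C1 | intermediate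
24 | (3R,4R,5S)-3-{3,5-bis(benzyloxy)-2-[3,5-bis(benzyloxy)benzoyl]phenyl}-5-[4-(benzyloxy)phenyl]-4-[3,5-bis(benzyloxy)phenyl]oxolan-2-one | O=C1O[C@H](c2ccc(OCc9ccccc9)cc2)[C@@H](c2cc(OCc9ccccc9)cc(OCc9ccccc9)c2)[C@@H]1c1cc(OCc9ccccc9)cc(OCc9ccccc9)c1C(=O)c1cc(OCc9ccccc9)cc(OCc9ccccc9)c1 | intermediate
25 | (3R,4R,5S)-3-{5-(benzyloxy)-2-[3,5-bis(benzyloxy)benzoyl]-3-hydroxyphenyl}-5-[4-(benzyloxy)phenyl]-4-[3,5-bis(benzyloxy)phenyl]oxolan-2-one | O=C1O[C@H](c2ccc(OCc9ccccc9)cc2)[C@@H](c2cc(OCc9ccccc9)cc(OCc9ccccc9)c2)[C@@H]1c1cc(OCc9ccccc9)cc(O)c1C(=O)c1cc(OCc9ccccc9)cc(OCc9ccccc9)c1 | intermediate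
26 | (3R,4R,5S)-3-{5-(benzyloxy)-2-[[3,5-bis(benzyloxy)phenyl](hydroxy)methyl]-3-hydroxyphenyl}-5-[4-(benzyloxy)phenyl]-4-[3,5-bis(benzyloxy)phenyl]oxolan-2-one, both carbinol epimers | O=C1O[C@H](c2ccc(OCc9ccccc9)cc2)[C@@H](c2cc(OCc9ccccc9)cc(OCc9ccccc9)c2)[C@@H]1c1cc(OCc9ccccc9)cc(O)c1C(O)c1cc(OCc9ccccc9)cc(OCc9ccccc9)c1 | intermediate
27 | (3R,4R,5S)-3-{5-(benzyloxy)-2-[[3,5-bis(benzyloxy)phenyl](4-methylbenzenesulfonyl)methyl]-3-hydroxyphenyl}-5-[4-(benzyloxy)phenyl]-4-[3,5-bis(benzyloxy)phenyl]oxolan-2-one, both epimers | O=C1O[C@H](c2ccc(OCc9ccccc9)cc2)[C@@H](c2cc(OCc9ccccc9)cc(OCc9ccccc9)c2)[C@@H]1c1cc(OCc9ccccc9)cc(O)c1C(c1cc(OCc9ccccc9)cc(OCc9ccccc9)c1)S(=O)(=O)c1ccc(C)cc1 | intermediate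
28 | limonene (one enantiomer; 28, 29, 31 and 33 are drawn without their configuration) | CC1=CCC(CC1)C(C)=C | starting material
29 | isothiocineole, 4,7,7-trimethyl-6-thiabicyclo[3.2.1]octane | CC1CCC2CC1SC2(C)C | intermediate
30 | [4-(benzyloxy)phenyl]methanol | OCc1ccc(OCc9ccccc9)cc1 | starting material
31 | 6-[4-(benzyloxy)benzyl]-4,7,7-trimethyl-6-thiabicyclo[3.2.1]octan-6-ium tetrafluoroborate (sulfur configuration as formed) | CC1CCC2CC1[S+](Cc1ccc(OCc9ccccc9)cc1)C2(C)C.F[B-](F)(F)F | intermediate
32 | ortho-quinone methide from 27: lactone as in 27, ring A as 5-(benzyloxy)-3-oxocyclohexa-1,5-dien-1-yl bearing a 3,5-bis(benzyloxy)benzylidene group at its C2 (formed in the flask) | O=C1O[C@H](c2ccc(OCc9ccccc9)cc2)[C@@H](c2cc(OCc9ccccc9)cc(OCc9ccccc9)c2)[C@@H]1C1=CC(OCc9ccccc9)=CC(=O)C1=Cc1cc(OCc9ccccc9)cc(OCc9ccccc9)c1 | intermediate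
33 | sulfonium ylide of 31 (formed in the flask) | CC1CCC2CC1[S+]([CH-]c1ccc(OCc9ccccc9)cc1)C2(C)C | intermediate
34 | (3R,4R,5S)-5-[4-(benzyloxy)phenyl]-4-[3,5-bis(benzyloxy)phenyl]-3-{(2R,3R)-6-(benzyloxy)-2-[4-(benzyloxy)phenyl]-3-[3,5-bis(benzyloxy)phenyl]-2,3-dihydro-1-benzofuran-4-yl}oxolan-2-one | O=C1O[C@H](c2ccc(OCc9ccccc9)cc2)[C@@H](c2cc(OCc9ccccc9)cc(OCc9ccccc9)c2)[C@@H]1c1cc(OCc9ccccc9)cc2c1[C@@H](c1cc(OCc9ccccc9)cc(OCc9ccccc9)c1)[C@H](c1ccc(OCc9ccccc9)cc1)O2 | intermediate
35 | lithium enolate of 34 (formed in the flask) | [Li+].[O-]C1O[C@H](c2ccc(OCc9ccccc9)cc2)[C@@H](c2cc(OCc9ccccc9)cc(OCc9ccccc9)c2)C=1c1cc(OCc9ccccc9)cc2c1[C@@H](c1cc(OCc9ccccc9)cc(OCc9ccccc9)c1)[C@H](c1ccc(OCc9ccccc9)cc1)O2 | intermediate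
36 | (3S,4R,5S)-epimer of 34 (ring A cis to the C4 aryl group) | O=C1O[C@H](c2ccc(OCc9ccccc9)cc2)[C@@H](c2cc(OCc9ccccc9)cc(OCc9ccccc9)c2)[C@H]1c1cc(OCc9ccccc9)cc2c1[C@@H](c1cc(OCc9ccccc9)cc(OCc9ccccc9)c1)[C@H](c1ccc(OCc9ccccc9)cc1)O2 | intermediate
37 | [4-(benzyloxy)phenyl]lithium (formed in the flask) | [Li]c1ccc(OCc9ccccc9)cc1 | intermediate
38 | [4-(benzyloxy)phenyl]cerium dichloride (formed in the flask) | Cl[Ce](Cl)c1ccc(OCc9ccccc9)cc1 | intermediate
39 | (3S,4R,5S)-2,5-bis[4-(benzyloxy)phenyl]-4-[3,5-bis(benzyloxy)phenyl]-3-{(2R,3R)-6-(benzyloxy)-2-[4-(benzyloxy)phenyl]-3-[3,5-bis(benzyloxy)phenyl]-2,3-dihydro-1-benzofuran-4-yl}oxolan-2-ol, both anomers | OC1(c2ccc(OCc9ccccc9)cc2)O[C@H](c2ccc(OCc9ccccc9)cc2)[C@@H](c2cc(OCc9ccccc9)cc(OCc9ccccc9)c2)[C@H]1c1cc(OCc9ccccc9)cc2c1[C@@H](c1cc(OCc9ccccc9)cc(OCc9ccccc9)c1)[C@H](c1ccc(OCc9ccccc9)cc1)O2 | intermediate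
40 | octa-O-benzyl ether of the target, (2S,3S,4R,5S)-2,5-bis[4-(benzyloxy)phenyl]-4-[3,5-bis(benzyloxy)phenyl]-3-{(2R,3R)-6-(benzyloxy)-2-[4-(benzyloxy)phenyl]-3-[3,5-bis(benzyloxy)phenyl]-2,3-dihydro-1-benzofuran-4-yl}oxolane | c9ccccc9COc1ccc(cc1)[C@H]2O[C@H](c3ccc(OCc9ccccc9)cc3)[C@@H](c3cc(OCc9ccccc9)cc(OCc9ccccc9)c3)[C@H]2c2cc(OCc9ccccc9)cc3c2[C@@H](c2cc(OCc9ccccc9)cc(OCc9ccccc9)c2)[C@H](c2ccc(OCc9ccccc9)cc2)O3 | intermediate
41 | (2S,3S,4R,5S)-2,5-bis(4-hydroxyphenyl)-4-(3,5-dihydroxyphenyl)-3-[(2R,3R)-3-(3,5-dihydroxyphenyl)-6-hydroxy-2-(4-hydroxyphenyl)-2,3-dihydro-1-benzofuran-4-yl]oxolane (CNP0202577.3) | Oc1ccc([C@H]2O[C@H](c3ccc(O)cc3)[C@@H](c3cc(O)cc(O)c3)[C@H]2c2cc(O)cc3c2[C@@H](c2cc(O)cc(O)c2)[C@H](c2ccc(O)cc2)O3)cc1 | target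

## Step count and uncertain steps

Total: 22 steps. Longest linear sequence: 16 steps (steps 5–15 and 18–22, from 8 to 41). Side branches: steps 1–4 (aryne precursor 7) and steps 16–17 (sulfonium salt 31).

**Step 18 (proposed new method).** The most likely failure is mismatched double stereodifferentiation. The face of the methide carbon of 32 favoured by the lactone substituent on C4′ need not be the face the chiral ylide selects. The crowded methide carbon may also slow C–C bond formation enough for ylide 33 to decay by sigmatropic rearrangement or for sulfinate to re-add. Fallback with known chemistry, setting out from 27 and returning at 34: the annulation is run under the same carbonate conditions with the achiral salt 1-[4-(benzyloxy)benzyl]thiolan-1-ium tetrafluoroborate F1, made from 30, thiolane and HBF4·OEt2 as in step 17. This is the established [4+1] annulation without reagent control. Because the lactone part is enantiopure, the two trans products are diastereomers, 34 and its (2′S,3′S) isomer F2, and are separated by chromatography.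

**Step 12 (key step).** C3 of 22 is fully substituted after attack and shielded by the C4 aryl group. C-arylation may therefore lose to O-arylation of the enolate, or the aryl anion may be protonated before it closes on the ketone, while unconsumed aryne oligomerises. Fallback setting out from 19 and returning at 24, which makes the two bonds in separate known operations:
- 1-Bromo-3,5-bis(benzyloxy)benzene F3 is made by benzylation of commercial 5-bromoresorcinol.
- F3 is acylated ortho to bromine and para to a benzyloxy group with 3,5-bis(benzyloxy)benzoyl chloride F4 (from the commercial acid and oxalyl chloride) under SnCl4 in CH2Cl2 at −20 °C (Friedel–Crafts acylation), giving (2-bromo-4,6-bis(benzyloxy)phenyl)[3,5-bis(benzyloxy)phenyl]methanone F5.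
- Lactone 19 is deprotonated with LiN(SiMe3)2, transmetalated with ZnCl2 and coupled with F5 under Pd(dba)2/P(t-Bu)3 (zerovalent palladium, α-arylation of a zinc ester enolate), which gives 24 directly.

**Step 9.** The dynamic part may fail: if racemisation of the α-centre is slower than hydride transfer, the reduction becomes a plain kinetic resolution and the enantiomeric purity at C4 suffers; weak syn/anti discrimination has the same effect after step 10. Should the anti mode dominate cleanly, the mirror-image catalyst leads to the same lactone 19 after step 10. Fallback setting out from 16 and returning at 19: reduction with NaBH4 gives the hydroxy esters F6 as a mixture of all stereoisomers. Treatment with CF3CO2H as in step 10 converges them on the racemic trans lactone, that is 19 together with its enantiomer F7. The two are separated by preparative chromatography on a chiral stationary phase.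

**Step 19.** Facial discrimination in the protonation may be poor. Ring A is twisted out of the enolate plane and is likely to turn its substituted ortho carbon (C3a′ with the dihydrofuran ring) towards the face anti to the C4 aryl group, the face the proton should use. The phenoxide formed may also re-epimerise the product towards trans. Fallback setting out from 34 and returning at 36: enolate 35 is quenched with N-bromosuccinimide to give the 3-bromo lactone F8. F8 is reduced with Bu3SnH and Et3B/air in toluene at −78 °C, where the bulky stannane transfers a hydrogen atom to the planar C3 radical anti to the C4 aryl group (a radical instead of an ionic delivery of hydrogen).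

**Step 21 (with step 20).** The C3 configuration may be lost, either by enolisation of the open hydroxy ketone form of 39 or by proton loss from the oxocarbenium ion to the enol ether, and C2 may epimerise if the Lewis acid acts above −78 °C. Fallback setting out from 39 and returning at 41: 39 is dehydrated with pyridinium p-toluenesulfonate over molecular sieves in toluene to the 4,5-dihydrofuran F9, in which C3 is planar. Hydrogenation over Pd(OH)2/C (H2, 5 bar, EtOAc/MeOH) then adds both hydrogens to C2=C3 from one face, so the 2,3-cis relation is fixed by the syn mechanism. Addition is expected anti to the directly adjacent C4 aryl group, and the benzyl ethers are removed in the same operation.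

## Further compounds

F1 | step 18 | 1-[4-(benzyloxy)benzyl]thiolan-1-ium tetrafluoroborate | C1CC[S+](C1)Cc1ccc(OCc9ccccc9)cc1.F[B-](F)(F)F
F2 | step 18 | (2′S,3′S) diastereomer of 34, (3R,4R,5S)-5-[4-(benzyloxy)phenyl]-4-[3,5-bis(benzyloxy)phenyl]-3-{(2S,3S)-6-(benzyloxy)-2-[4-(benzyloxy)phenyl]-3-[3,5-bis(benzyloxy)phenyl]-2,3-dihydro-1-benzofuran-4-yl}oxolan-2-one | O=C1O[C@H](c2ccc(OCc9ccccc9)cc2)[C@@H](c2cc(OCc9ccccc9)cc(OCc9ccccc9)c2)[C@@H]1c1cc(OCc9ccccc9)cc2c1[C@H](c1cc(OCc9ccccc9)cc(OCc9ccccc9)c1)[C@@H](c1ccc(OCc9ccccc9)cc1)O2
F3 | step 12 | 1-bromo-3,5-bis(benzyloxy)benzene | Brc1cc(OCc9ccccc9)cc(OCc9ccccc9)c1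
F4 | step 12 | 3,5-bis(benzyloxy)benzoyl chloride | O=C(Cl)c1cc(OCc9ccccc9)cc(OCc9ccccc9)c1
F5 | step 12 | (2-bromo-4,6-bis(benzyloxy)phenyl)[3,5-bis(benzyloxy)phenyl]methanone | O=C(c1cc(OCc9ccccc9)cc(OCc9ccccc9)c1)c1c(Br)cc(OCc9ccccc9)cc1OCc9ccccc9
F6 | step 9 | ethyl 4-[4-(benzyloxy)phenyl]-3-[3,5-bis(benzyloxy)phenyl]-4-hydroxybutanoate, mixture of all four stereoisomers | CCOC(=O)CC(c1cc(OCc9ccccc9)cc(OCc9ccccc9)c1)C(O)c1ccc(OCc9ccccc9)cc1
F7 | step 9 | (4S,5R)-5-[4-(benzyloxy)phenyl]-4-[3,5-bis(benzyloxy)phenyl]oxolan-2-one, enantiomer of 19 | O=C1O[C@@H](c2ccc(OCc9ccccc9)cc2)[C@H](c2cc(OCc9ccccc9)cc(OCc9ccccc9)c2)C1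
F8 | step 19 | (4R,5S)-3-bromo-5-[4-(benzyloxy)phenyl]-4-[3,5-bis(benzyloxy)phenyl]-3-{(2R,3R)-6-(benzyloxy)-2-[4-(benzyloxy)phenyl]-3-[3,5-bis(benzyloxy)phenyl]-2,3-dihydro-1-benzofuran-4-yl}oxolan-2-one, C3 configuration of no consequence | O=C1O[C@H](c2ccc(OCc9ccccc9)cc2)[C@@H](c2cc(OCc9ccccc9)cc(OCc9ccccc9)c2)C1(Br)c1cc(OCc9ccccc9)cc2c1[C@@H](c1cc(OCc9ccccc9)cc(OCc9ccccc9)c1)[C@H](c1ccc(OCc9ccccc9)cc1)O2
F9 | step 21 | (4S,5S)-2,5-bis[4-(benzyloxy)phenyl]-4-[3,5-bis(benzyloxy)phenyl]-3-{(2R,3R)-6-(benzyloxy)-2-[4-(benzyloxy)phenyl]-3-[3,5-bis(benzyloxy)phenyl]-2,3-dihydro-1-benzofuran-4-yl}-4,5-dihydrofuran | c9ccccc9COc1ccc(cc1)C2=C(c3cc(OCc9ccccc9)cc4c3[C@@H](c3cc(OCc9ccccc9)cc(OCc9ccccc9)c3)[C@H](c3ccc(OCc9ccccc9)cc3)O4)[C@H](c3cc(OCc9ccccc9)cc(OCc9ccccc9)c3)[C@@H](c3ccc(OCc9ccccc9)cc3)O2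
A1 | alternative 1 | 4,5-trans-2,3,4,5-tetraaryl-4,5-dihydrofuran (C2=C3 enol ether), product of the key step | c9ccccc9COc1ccc(cc1)C2=C(c3cc(OCc9ccccc9)cc4c3[C@@H](c3cc(OCc9ccccc9)cc(OCc9ccccc9)c3)[C@H](c3ccc(OCc9ccccc9)cc3)O4)[C@H](c3cc(OCc9ccccc9)cc(OCc9ccccc9)c3)[C@@H](c3ccc(OCc9ccccc9)cc3)O2
A2 | alternative 1 | 1-[4-(benzyloxy)phenyl]-3-[3,5-bis(benzyloxy)phenyl]-2-{(2R,3R)-6-(benzyloxy)-2-[4-(benzyloxy)phenyl]-3-[3,5-bis(benzyloxy)phenyl]-2,3-dihydro-1-benzofuran-4-yl}prop-2-en-1-one | O=C(c1ccc(OCc9ccccc9)cc1)C(=Cc1cc(OCc9ccccc9)cc(OCc9ccccc9)c1)c1cc(OCc9ccccc9)cc2c1[C@@H](c1cc(OCc9ccccc9)cc(OCc9ccccc9)c1)[C@H](c1ccc(OCc9ccccc9)cc1)O2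
A3 | alternative 1 | donor–acceptor cyclopropane, [4-(benzyloxy)phenyl]{3-[4-(benzyloxy)phenyl]-2-[3,5-bis(benzyloxy)phenyl]-1-(dihydrobenzofuran-4-yl)cyclopropyl}methanone, ring configuration not fixed | O=C(c1ccc(OCc9ccccc9)cc1)C1(c2cc(OCc9ccccc9)cc3c2[C@@H](c2cc(OCc9ccccc9)cc(OCc9ccccc9)c2)[C@H](c2ccc(OCc9ccccc9)cc2)O3)C(c2cc(OCc9ccccc9)cc(OCc9ccccc9)c2)C1c1ccc(OCc9ccccc9)cc1
33a | alternative 1 | sulfonium ylide of (1R,4R,5R)-6-[4-(benzyloxy)benzyl]isothiocineolium tetrafluoroborate (formed in the flask; salt made from (R)-limonene by the method of steps 16–17) | C[C@@H]1CC[C@@H]2C[C@H]1[S+]([CH-]c1ccc(OCc9ccccc9)cc1)C2(C)C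
A4 | alternative 2 | octa-O-benzyl ether of the target (identical with 40), product of the key step | c9ccccc9COc1ccc(cc1)[C@H]2O[C@H](c3ccc(OCc9ccccc9)cc3)[C@@H](c3cc(OCc9ccccc9)cc(OCc9ccccc9)c3)[C@H]2c2cc(OCc9ccccc9)cc3c2[C@@H](c2cc(OCc9ccccc9)cc(OCc9ccccc9)c2)[C@H](c2ccc(OCc9ccccc9)cc2)O3
A5 | alternative 2 | (2S,3S,4R,5S)-oxolane bearing on C3 a 5-(benzyloxy)-3-hydroxy-2-{[3,5-bis(benzyloxy)phenyl](4-methylbenzenesulfonyl)methyl}phenyl group | c9ccccc9COc1ccc(cc1)[C@H]1O[C@H](c2ccc(OCc9ccccc9)cc2)[C@@H](c2cc(OCc9ccccc9)cc(OCc9ccccc9)c2)[C@H]1c1cc(OCc9ccccc9)cc(O)c1C(c1cc(OCc9ccccc9)cc(OCc9ccccc9)c1)S(=O)(=O)c1ccc(C)cc1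
A6 | alternative 3 | 2,3-cis lactone with the carbonyl at C5 (target numbering: ArP on C2, dihydrobenzofuranyl on C3, ArR on C4), product of the key step | c9ccccc9COc1ccc(cc1)[C@H]2OC(=O)[C@H](c3cc(OCc9ccccc9)cc(OCc9ccccc9)c3)[C@H]2c2cc(OCc9ccccc9)cc3c2[C@@H](c2cc(OCc9ccccc9)cc(OCc9ccccc9)c2)[C@H](c2ccc(OCc9ccccc9)cc2)O3
A7 | alternative 3 | (E)-2-[3,5-bis(benzyloxy)phenyl]-3-{(2R,3R)-6-(benzyloxy)-2-[4-(benzyloxy)phenyl]-3-[3,5-bis(benzyloxy)phenyl]-2,3-dihydro-1-benzofuran-4-yl}prop-2-enal | O=C/C(c1cc(OCc9ccccc9)cc(OCc9ccccc9)c1)=C/c1cc(OCc9ccccc9)cc2c1[C@@H](c1cc(OCc9ccccc9)cc(OCc9ccccc9)c1)[C@H](c1ccc(OCc9ccccc9)cc1)O2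
A8 | alternative 3 | 4-(benzyloxy)benzaldehyde | O=Cc1ccc(OCc9ccccc9)cc1
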